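## Assumptions
- The target is (2S)-2′,5,7-trihydroxy-8-prenyl-5′-(1,1-dimethylallyl)flavanone. The SMILES [C@@H] centre works out to S by CIP.
- 2′,4′-Dihydroxy-6′-methoxyacetophenone, prenyl-Bpin and 4-bromophenol are treated as commercial.
- Catalysts, bases and solvents that leave no atoms in the product are not numbered.

## Retrosynthetic overview
1. The target comes from global deprotection (two MOM groups and the chelated 5-OMe) of the protected (2S)-flavanone **13**.
2. **13** comes from an enantioselective intramolecular oxa-Michael cyclisation of 2′-hydroxychalcone **12**. This forms the pyranone ring last and sets C2.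
3. **12** comes from a Claisen–Schmidt condensation of acetophenone **11** with salicylaldehyde **7**. Both aromatic rings are built before any ring closure.
4. **7** comes from ortho-formylation of the reverse-prenylated MOM aryl ether **5**, which comes from Pd-catalysed γ-selective prenylation of aryl bromide **3**.
5. **11** comes from C3′-prenylation and 4′-O-MOM protection of **8**. The 6′-OMe blocks the wrong cyclisation regiochemistry, so only the 2′-OH can close, giving the 8-prenyl product.

## Route

**Step 1**
Reactants: **1** 4-bromophenol; **2** chloromethyl methyl ether (MOMCl)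
Product: **3** 1-bromo-4-(methoxymethoxy)benzene
Conditions: MOMCl, i-Pr2NEt, CH2Cl2, 0 °C → rt
Reagents that add atoms: MOMCl, COCCl
Why: Standard phenol O-alkylation gives a MOM ether that later serves as an ortho-directing group and a base-stable protecting group. No stereocentre is involved.

**Step 2**
Reactants: **3**; **4** prenylboronic acid pinacol ester (2-(3-methylbut-2-en-1-yl)-4,4,5,5-tetramethyl-1,3,2-dioxaborolane)
Product: **5** 1-(methoxymethoxy)-4-(2-methylbut-3-en-2-yl)benzene
Conditions: Pd2(dba)3, bulky biaryl monophosphine (tBuXPhos-type), K3PO4, THF/H2O, 60 °C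
Reagents that add atoms: prenyl-Bpin, CC(C)=CCB1OC(C)(C)C(C)(C)O1
Why: In a Suzuki–Miyaura coupling of an allylboronate, SE2′ transmetalation followed by a bulky ligand directing C–C bond formation at the tertiary γ-carbon gives the reverse-prenyl (1,1-dimethylallyl) arene. The quaternary centre is achiral.

**Step 3**
Reactants: **5**; **6** N,N-dimethylformamide (DMF)
Product: **7** 2-(methoxymethoxy)-5-(2-methylbut-3-en-2-yl)benzaldehyde
Conditions: n-BuLi, TMEDA, THF, 0 °C; then DMF, −78 °C → rt; NH4Cl work-up
Reagents that add atoms: DMF, CN(C)C=O (supplies the CHO carbon)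
Why: Directed ortho-metalation by the OMOM group occurs at the only ortho C–H position that is not blocked. The quaternary carbon has no benzylic C–H, so lateral lithiation cannot compete. The aryllithium is then formylated with DMF.

**Step 4**
Reactants: **8** 2′,4′-dihydroxy-6′-methoxyacetophenone; **9** prenyl bromide (1-bromo-3-methylbut-2-ene)
Product: **10** 1-[2,4-dihydroxy-6-methoxy-3-(3-methylbut-2-en-1-yl)phenyl]ethan-1-one
Conditions: KOH (2.2 equiv), H2O, 0 °C → rt; **9** (1.0 equiv) added slowly
Reagents that add atoms: prenyl bromide, CC(C)=CCBr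
Why: Phenoxide C-alkylation (ortho-selective in water) occurs at C3′, between the two oxygens. Using one equivalent limits the product to mono-prenylation, and chromatography removes the C5′, O-prenyl and di-prenyl by-products. The yield is modest, about 30–40%.

**Step 5**
Reactants: **10**; **2** MOMCl
Product: **11** 1-[2-hydroxy-6-methoxy-4-(methoxymethoxy)-3-(3-methylbut-2-en-1-yl)phenyl]ethan-1-one
Conditions: MOMCl (1.1 equiv), i-Pr2NEt, CH2Cl2, 0 °C
Reagents that add atoms: MOMCl, COCCl
Why: The 4′-OH is the most acidic and is not chelated. The 2′-OH is hydrogen-bonded to the acetyl carbonyl and stays free, which is what the later cyclisation needs.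

**Step 6**
Reactants: **11**; **7**
Product: **12** (E)-1-[2-hydroxy-6-methoxy-4-(MOMO)-3-prenylphenyl]-3-[2-(MOMO)-5-(2-methylbut-3-en-2-yl)phenyl]prop-2-en-1-one
Conditions: KOH (aq.), EtOH, rt, 48 h; then NH4Cl/AcOH to pH ≈ 5
Reagents that add atoms: none
Why: Claisen–Schmidt aldol condensation gives the E-chalcone. Under basic conditions the 2′-phenoxide is stable and does not cyclise, so no racemic flavanone forms.

**Step 7**
Reactants: **12**
Product: **13** (2S)-2-[2-(MOMO)-5-(2-methylbut-3-en-2-yl)phenyl]-7-(MOMO)-5-methoxy-8-(3-methylbut-2-en-1-yl)chroman-4-one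
Conditions: quinine- or quinidine-derived bifunctional thiourea catalyst (20 mol %), toluene, 40 °C, 3–4 d
Reagents that add atoms: none (isomerisation)
Why: An enantioselective intramolecular oxa-Michael addition. The tertiary amine deprotonates the 2′-OH while the thiourea binds the enone, so phenoxide attack on the β-carbon sets C2. The 6′-OMe lacks the second chelating OH, so the flavanone is thermodynamically favoured. The catalyst pseudo-enantiomer is chosen to give (2S), and the configuration is confirmed by rotation/CD against known (2S)-flavanones.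

**Step 8**
Reactants: **13**
Product: **14** target, (2S)-2′,5,7-trihydroxy-8-prenyl-5′-(1,1-dimethylallyl)flavanone
Conditions: BCl3 (6 equiv), CH2Cl2, −78 → −10 °C, 1 h; cold MeOH quench, then NaHCO3 work-up
Reagents that add atoms: none
Why: BCl3 cleaves both aryl MOM ethers. It also cleaves the 5-OMe selectively, because that group is chelated by the C4 carbonyl. No base is present, so the C2 stereocentre is not epimerised.

## Compound list
1 | 4-bromophenol | Oc1ccc(Br)cc1 | starting material
2 | chloromethyl methyl ether | COCCl | starting material (reagent)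
3 | 1-bromo-4-(methoxymethoxy)benzene | COCOc1ccc(Br)cc1 | intermediate
4 | prenyl-Bpin | CC(C)=CCB1OC(C)(C)C(C)(C)O1 | starting material
5 | 1-(methoxymethoxy)-4-(2-methylbut-3-en-2-yl)benzene | C=CC(C)(C)c1ccc(OCOC)cc1 | intermediate
6 | N,N-dimethylformamide | CN(C)C=O | starting material (reagent)
7 | 2-(methoxymethoxy)-5-(2-methylbut-3-en-2-yl)benzaldehyde | C=CC(C)(C)c1ccc(OCOC)c(C=O)c1 | intermediate
8 | 2′,4′-dihydroxy-6′-methoxyacetophenone | CC(=O)c1c(O)cc(O)cc1OC | starting material
9 | prenyl bromide | CC(C)=CCBr | starting material
10 | 2′,4′-dihydroxy-6′-methoxy-3′-prenylacetophenone | CC(=O)c1c(O)c(CC=C(C)C)c(O)cc1OC | intermediate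
11 | 2′-hydroxy-6′-methoxy-4′-MOMO-3′-prenylacetophenone | CC(=O)c1c(O)c(CC=C(C)C)c(OCOC)cc1OC | intermediate
12 | (E)-chalcone, protected | C=CC(C)(C)c1ccc(OCOC)c(/C=C/C(=O)c2c(OC)cc(OCOC)c(CC=C(C)C)c2O)c1 | intermediate
13 | (2S)-flavanone, protected | C=CC(C)(C)c1ccc(OCOC)c([C@@H]2CC(=O)c3c(OC)cc(OCOC)c(CC=C(C)C)c3O2)c1 | intermediate
14 | (2S)-2′,5,7-trihydroxy-8-prenyl-5′-(1,1-dimethylallyl)flavanone | C=CC(C)(C)c1ccc(O)c([C@@H]2CC(=O)c3c(O)cc(O)c(CC=C(C)C)c3O2)c1 | target

## Totals
- Total steps: 8.
- Longest linear sequence: 6 steps (1 → 2 → 3 → 6 → 7 → 8).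

## Three steps most likely to fail
1. **Step 7 (enantioselective oxa-Michael).** The acceptor is electron-rich and the reaction is reversible, so conversion and ee may be poor.
   - Fallback: cyclise racemically (NaOAc, EtOH, reflux, or pyrrolidine) and resolve **13** by preparative chiral HPLC. A chalcone isomerase enzymatic cyclisation of **12** is an alternative.
2. **Step 2 (Pd reverse prenylation).** Linear versus branched selectivity may be poor.
   - Fallback: start from 4-(MOMO)phenylacetonitrile, gem-dimethylate (NaH, MeI), reduce with DIBAL to the aldehyde, and carry out Wittig methylenation (Ph3P=CH2). This gives **5** without Pd.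
3. **Step 4 (C3′-prenylation).** Regioselectivity and yield are modest.
   - Fallback: use 5-methoxyresorcinol. Make the bis-MOM ether, lithiate between the two OMOM groups and prenylate, remove the MOM groups, then acetylate (Ac2O, BF3·OEt2). This reaches **10** with unambiguous regiochemistry.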